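All runs were computed from invented constants; the scatter is artificial.

Which of the four flasks holds the most D at 4.0 min, given that D is made from Q and J and, by the look of the runs, is then lost to G?

- the best flask by amount of D, in percent of the Q charged; "all alike" if 1.5 percentage points covers them all (amber / blue / red / violet / all alike)
- amount of D at the end, in percent of the Q charged, amber
- amount of D at the end, in percent of the Q charged, blue
- amount of D at the end, in percent of the Q charged, red
- amount of D at the end, in percent of the Q charged, violet

| flask | Q | J | L | temperature | remark | time |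
|---|---|---|---|---|---|---|
| winter | 0.020 M | 0.98 equiv | 0.10 equiv | 20 °C | run made earlier |  |
| midnight | 0.028 M | 0.98 equiv | 0.10 equiv | 31 °C | run made earlier |  |
| spring | 0.044 M | 0.98 equiv | 0.10 equiv | 20 °C | run made earlier |  |
| amber | 0.020 M | 0.980 equiv (in portions, 2, over 1.5 min) | 0.100 equiv | 25 °C | first portion at the start, last at 1.5 min | 4.0 min |
| blue | 0.020 M (fed, over 1.5 min) | 0.980 equiv | 0.100 equiv | 25 °C | all else is in the flask from the start; the feed brings no volume worth counting | 4.0 min |
| red | 0.020 M | 0.980 equiv (fed, over 1.5 min) | 0.100 equiv | 25 °C | all else is in the flask from the start; the feed brings no volume worth counting | 4.0 min |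
| violet | 0.020 M | 0.980 equiv (fed, over 1.5 min) | 0.100 equiv |  | the addition at −15 °C, then warmed to 25 °C; the feed brings no volume worth counting | 4.0 min |

- winter (time / min: D / %, Q / %): 0.200: 63.6, 36.3; 0.667: 77.3, 18.3; 1.00: 78.2, 15.2; 1.50: 77.6, 13.3; 2.50: 71.9, 12.5
- midnight (time / min: D / %, Q / %): 0.250: 77.8, 17.1; 0.833: 69.8, 12.3; 1.33: 61.5, 12.4; 2.50: 44.6, 12.0; 3.00: 38.0, 12.2
- spring (time / min: D / %, Q / %): 0.250: 79.2, 19.8; 0.500: 81.7, 14.5; 0.833: 82.5, 12.9; 1.50: 79.0, 12.0; 3.00: 69.5, 12.4

(scatter of a reading: 0.5 percentage points)

- on the list of suspects stand: D -> G; Q + J -> D; J + L -> X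

Late in the spring run Q rests at 12.0%, and late in the midnight run at 12.2%. That is about what 0.980 equiv of J less 0.100 equiv of L leaves unmatched, so you can take 88.0% of the charge as the ceiling for D.

While Q stands flat, the fall of D reads as loss. Spring gives 0.0854 min⁻¹ at 20 °C, midnight gives 0.281 min⁻¹ at 31 °C, and the same factor per degree gives 0.147 min⁻¹ at 25 °C. Its inverse, 6.82 min, is the warm lifetime of D, its first-order lifetime at 25 °C. The rule is to count lifetimes: D left is the ceiling times exp(−warm time / lifetime).

Carried down to −15 °C, the same factor gives a lifetime of 515 min, far longer than the 1.5 min of the addition. So in violet you start the clock at the end of the addition, and the warm time is 2.50 min, which gives 61.0%.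

Blue and red are fed over the 1.5 min at 25 °C. Put the mean birth of their D at half that time: the warm time is 3.25 min, or 0.477 lifetimes, which gives 54.6%. Amber takes its last portion of J at the end of that time, so you should expect its D to be born later and to stand somewhat above this figure. Your reckoning therefore puts violet ahead of blue and red by 6.4 percentage points, wider than the margin of 1.5 points.

The forecast named violet, with 56.8%, 56.4%, 56.5% and 62% for amber, blue, red and violet, on the ground that “D loss is first order and independent of concentration”; its blue figure stands above yours.

The flasks give 56.7% for amber, 55.6% for blue, 56.3% for red and 62.1% for violet, so violet is best.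

    D → G (k = 0.00244 s⁻¹, Ea = 85.0 kJ mol⁻¹)
    Q + J → D (k = 13.7 M⁻¹ s⁻¹, Ea = 52.0 kJ mol⁻¹)
    J + L → X (k = 57.2 M⁻¹ s⁻¹, Ea = 38.0 kJ mol⁻¹)
    (constants at 25 °C)

Taking the path from D to G away moves the gap between violet and blue from 6.5 points to −0.035 points, the largest single effect. Read back through the lifetime, blue's 55.6% means 3.13 min of warm time and violet's 62.1% means 2.38 min. Blue left until 40.0 min counts 5.76 lifetimes, which gives 0.279%, and that flask holds 0.286%.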